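Elm stands twice as long as cedar on the same charge, and violet's monomer in chains climbs from 10% to 31% between its first and last readings. Yet a longer run need not give longer chains.

| setting | ochre | green | violet | elm | cedar |
|---|---|---|---|---|---|
| free monomer | 0.050 M | 0.075 M | 0.10 M | 0.10 M | 0.10 M |
| transfer agent | 0.010 M | 0.010 M | 0.010 M | 0.0100 M | 0.0100 M |
| pre-initiator | 2.1 mol% | 2.1 mol% | 3.2 mol% | 2.1 mol% | 2.1 mol% |
| remark | run made earlier | run made earlier | run made earlier |  |  |
| time |  |  |  | 10 d | 5.0 d |

- ochre (time / d: monomer in chains / %): 1.04: 0; 1.67: 0; 3.00: 4; 6.00: 6; 12.0: 7
- green (time / d: monomer in chains / %): 1.04: 3; 3.00: 8; 6.00: 9; 8.00: 14; 12.0: 15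
- violet (time / d: monomer in chains / %): 2.50: 10; 5.00: 19; 8.00: 27; 10.0: 26; 12.0: 31

(standard deviation of a reading: 2 percentage points)

- the average divides the monomer in chains by the number of chains begun, living and dead together
- what was read earlier has a scatter of 2 percentage points, one standard deviation
- the earlier runs do not show the number of chains; that part of a forecast is a guess

* which of the two ends with the longer chains by the average number of monomer units in a chain (chains begun, living or dead) ("neither" if they lie within 10%) (elm / cedar / neither)
* average number of monomer units in a chain (chains begun, living or dead) at the end, elm
* average number of monomer units in a chain (chains begun, living or dead) at the end, cedar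

At 12.0 d, violet reads 0.0310 M of monomer in chains, from 0.00320 M of pre-initiator charged. If each chain starts from one pre-initiator, this reading puts its chains at about 9.69 units or more.

In my own reckoning, a growing chain either adds free monomer or meets transfer agent, so chains and monomer in chains should rise together, with the length following [free monomer]/[transfer agent]. The length per unit of that ratio, taken as units per pre-initiator charged at the last reading, divided by the charged ratio, reads 0.969 in violet (the inverse of the usual transfer constant). Green gives 0.952, and ochre gives 0.667, though its 7% carries a scatter of 2 percentage points.

Replacing the changing ratio by its charged value should cost little in elm: one transfer agent lost per pre-initiator charged would take 0.00210 M of 0.0100 M, a share of 21.0%, while the 22% of free monomer that the forecast expects to be taken pulls the ratio the other way. So elm and cedar should both reach about 9.69 units, a figure on the low side if some of violet's pre-initiator remained unspent.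

The forecast differs: it names elm as the longer, with 2.5 (1.6 to 7) for elm and 1.8 (1.1 to 6) for cedar: “I lean towards elm being longer, with wide ranges.”

The simulation gives neither: elm 11.6, cedar 11.2.

    free monomer + initiator → living end + monomer in chains (k = 6.69 × 10⁻⁴ M⁻¹ s⁻¹)
    free monomer + living end → monomer in chains + living end, rate k2*[living end]*[free monomer] (k = 0.00316 M⁻¹ s⁻¹)
    living end + transfer agent → dead chain (kL = 0.00286 M⁻¹ s⁻¹)
    pre-initiator → initiator (k = 1.65 × 10⁻⁶ s⁻¹)

From 5.00 d to 10.0 d, elm's monomer in chains went from 11.6% to 18.3% and its dead chains from 9.70 × 10⁻⁴ M to 0.00154 M, and the reckoned 9.69 units stand against elm's 11.6. A neighbour of elm charged with 0.0040 M of transfer agent has a ratio of 25.0, so 0.969 reckons 24.2 units. That flask ended with 40.0% monomer in chains and an average of 25.4 units.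

The numbers in the tables were generated by integration with constants of no real substance; the scatter is artificial.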